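**Plan**

1. The target core is numbered as a 7-oxabicyclo[4.1.0]heptan-2-one: C1 (epoxide, methyl), C2 (C=O), C3 (O-tigloyl), C4 (side chain), C5 (CH2), C6 (epoxide CH). Retrosynthetic cuts, in order: the C–OOH bond; the bond between the side-chain carbonyl carbon and the methylene-bearing carbon; the epoxide oxygen (back to a C1=C6 alkene); last, together, the ring bonds C3–C4 and C1–C6.
2. Enabling feature: ketone C2 sits between two α-carbons, C3 (which keeps its tigloyloxy group) and C1 (the epoxide stands for a C1=C6 enone alkene), and C4–C5–C6 is the β-carbon/α-carbon/carbonyl carbon of an enal. The carbocycle is therefore a [3+3] union of a tigloyloxy β-keto ester (1,3-bis-nucleophile; the ester only activates and leaves as CO2) with a 2,4-dienal (1,3-bis-electrophile) by Michael addition and aldol condensation.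
3. Forward: dienal 4 (one step) and keto ester 8 (two steps) give cyclohexenone 12 in one operation. The ring ketone is then reduced to a carbinol to steer the epoxide, the side chain is joined at the bromoalkene, both carbinols are oxidised together, and the hydroperoxide is introduced last.
4. Stereochemistry: C4 from the chiral amine catalyst; C3 by acid equilibration trans to C4; the epoxide face (cis to the C4 substituent, the face that nucleophilic epoxidation of the enone should not give) from axial hydride delivery followed by hydroxyl-directed epoxidation.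
5. Alkene geometries come from tiglic acid, the stabilised ylide and the ene reaction.

Key step: step 4

Remark: the face selectivity assigned to the (S)-catalyst follows the usual shielding model of its E-iminium ion; if the opposite sense were met, the (R)-catalyst would be used and nothing else changes.

**Route**

Step 1
Reactants: 1 2-bromoprop-2-en-1-ol; 2 (triphenylphosphoranylidene)acetaldehyde
Product: 4 (2E)-4-bromopenta-2,4-dienal, via 2-bromoprop-2-enal 3 (not isolated)
Conditions: MnO2 (activated, 10 equiv), 2 (1.0 equiv), CH2Cl2, rt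
Reagents that add atoms: none
Why: Tandem allylic oxidation–Wittig olefination, in which the polymerisation-prone aldehyde 3 is trapped as it forms by the stabilised formyl ylide, which should give the E-enal and should react much more slowly with the conjugated product than with 3.

Step 2
Reactants: 5 tert-butyl 3-oxopentanoate
Product: 6 tert-butyl 2-bromo-3-oxopentanoate (racemic)
Conditions: NBS (1.05 equiv), NH4OAc (10 mol %), Et2O, rt
Reagents that add atoms: N-bromosuccinimide, O=C1CCC(=O)N1Br
Why: Electrophilic α-bromination of a 1,3-dicarbonyl compound through its enol at the doubly activated carbon; the stereocentre formed is racemic and is destroyed in step 4.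

Step 3
Reactants: 6 tert-butyl 2-bromo-3-oxopentanoate; 7 tiglic acid [(2E)-2-methylbut-2-enoic acid]
Product: 8 tert-butyl 2-{[(2E)-2-methylbut-2-enoyl]oxy}-3-oxopentanoate (racemic)
Conditions: KHCO3 (1.2 equiv), DMF, rt
Reagents that add atoms: none
Why: SN2 alkylation of the carboxylate formed in the flask by the activated secondary α-bromide, which puts the tigloyloxy group on the carbon that becomes C3 of the target and should leave the E-alkene untouched.

Step 4
Reactants: 4 (2E)-4-bromopenta-2,4-dienal; 8 tert-butyl 2-{[(2E)-2-methylbut-2-enoyl]oxy}-3-oxopentanoate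
Product: 12 (1S,6R)-6-(1-bromoethenyl)-3-methyl-2-oxocyclohex-3-en-1-yl (2E)-2-methylbut-2-enoate, via Michael adduct 9 (not isolated), via cyclohexenone tert-butyl ester 10 (not isolated), via keto acid 11 (not isolated)
Conditions: (S)-2-[diphenyl(trimethylsilyloxy)methyl]pyrrolidine (10 mol %), PhCO2H (10 mol %), toluene, 0 °C to rt; then TsOH·H2O (30 mol %), toluene, 80 °C
Reagents that add atoms: none
Why: Proposed new method: the amine and 4 form an E-iminium ion, the enol of 8 adds through its acyloxy-bearing carbon to the β-carbon (Michael addition, first ring bond, 9), and on acidification the enol of the ethyl ketone attacks the aldehyde (aldol addition, second ring bond), water is lost to enone 10, the tert-butyl ester falls to acid 11, and this β-keto acid loses CO2 to a dienol that ketonises to 12. The closest known reaction type is the amine-catalysed Michael addition of α-unsubstituted β-keto esters to enals followed by acid-promoted aldol condensation and decarboxylation to 5-substituted cyclohex-2-enones; new here is a donor that already carries the acyloxy group, so that its carbon becomes fully substituted in the addition and the oxygen is kept when the carboxyl group leaves. The ring closes by a 6-(enolendo)-exo-trig aldol addition. The bromoethenyl-bearing centre is set by the catalyst, whose diphenyl(silyloxy)methyl group should cover the Re face of the iminium β-carbon so that the donor adds to the Si face, and the acyloxy-bearing centre is set on ketonisation under equilibrating acid, which should leave the ester equatorial and trans to the bromoethenyl group. The step needs 1,4- and not 1,6-addition to the dienal, which the larger LUMO coefficient and the closeness of the β-carbon to the iminium nitrogen should secure, and it needs one aldol regiochemistry, which is secured because the second α-carbon of the ketone is quaternary and the aldehyde enol could only close a four-membered ring.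

Step 5
Reactants: 12 (1S,6R)-6-(1-bromoethenyl)-3-methyl-2-oxocyclohex-3-en-1-yl (2E)-2-methylbut-2-enoate
Product: 13 (1S,2S,6R)-6-(1-bromoethenyl)-2-hydroxy-3-methylcyclohex-3-en-1-yl (2E)-2-methylbut-2-enoate
Conditions: NaBH4, CeCl3·7H2O, MeOH, −78 °C
Reagents that add atoms: none
Why: Luche reduction, in which the cerium-activated carbonyl is reduced 1,2 and the hydride should enter axially on the half-chair that holds both ring substituents equatorial, giving the equatorial carbinol cis to the bromoethenyl group and trans to the ester, while the low temperature should keep the tiglate from migrating to the new hydroxyl.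

Step 6
Reactants: 13 (1S,2S,6R)-6-(1-bromoethenyl)-2-hydroxy-3-methylcyclohex-3-en-1-yl (2E)-2-methylbut-2-enoate
Product: 14 (1R,2R,3S,4R,6S)-4-(1-bromoethenyl)-2-hydroxy-1-methyl-7-oxabicyclo[4.1.0]heptan-3-yl (2E)-2-methylbut-2-enoate
Conditions: VO(acac)2 (5 mol %), t-BuOOH (1.5 equiv, decane), CH2Cl2, 0 °C to rt
Reagents that add atoms: tert-butyl hydroperoxide, CC(C)(C)OO
Why: Hydroxyl-directed epoxidation, in which the vanadium alkoxide of the allylic alcohol delivers oxygen from bound hydroperoxide to the ring alkene on the face of the hydroxyl group, setting both epoxide carbons cis to the bromoethenyl group and leaving the bromoalkene and the electron-poor tiglate alkene alone.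

Step 7
Reactants: 15 4-methylpent-3-en-1-ol
Product: 16 4-methylpent-3-enal (used at once as a solution)
Conditions: Dess–Martin periodinane (1.1 equiv), NaHCO3, CH2Cl2, 0 °C
Reagents that add atoms: none
Why: Dess–Martin oxidation of a primary alcohol under buffered, non-basic conditions, which should deliver the β,γ-unsaturated aldehyde without moving the alkene into conjugation.

Step 8
Reactants: 14 (1R,2R,3S,4R,6S)-4-(1-bromoethenyl)-2-hydroxy-1-methyl-7-oxabicyclo[4.1.0]heptan-3-yl (2E)-2-methylbut-2-enoate; 16 4-methylpent-3-enal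
Product: 17 (1R,2R,3S,4S,6S)-2-hydroxy-4-(3-hydroxy-6-methylhepta-1,5-dien-2-yl)-1-methyl-7-oxabicyclo[4.1.0]heptan-3-yl (2E)-2-methylbut-2-enoate (both epimers at the side-chain carbinol)
Conditions: CrCl2 (4 equiv), NiCl2 (2 mol %), 16 (2 equiv), DMF, rt
Reagents that add atoms: none
Why: Nozaki–Hiyama–Kishi coupling, in which zerovalent nickel inserts into the C–Br bond and hands the alkenyl group to trivalent chromium, whose alkenyl species adds only to the aldehyde and should tolerate the free hydroxyl, the epoxide and the ester; the new carbinol centre forms as a mixture that step 9 erases.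

Step 9
Reactants: 17 (1R,2R,3S,4S,6S)-2-hydroxy-4-(3-hydroxy-6-methylhepta-1,5-dien-2-yl)-1-methyl-7-oxabicyclo[4.1.0]heptan-3-yl (2E)-2-methylbut-2-enoate
Product: 18 (1S,3S,4S,6S)-1-methyl-4-(6-methyl-3-oxohepta-1,5-dien-2-yl)-2-oxo-7-oxabicyclo[4.1.0]heptan-3-yl (2E)-2-methylbut-2-enoate
Conditions: Dess–Martin periodinane (3 equiv), NaHCO3, CH2Cl2, 0 °C to rt
Reagents that add atoms: none
Why: Dess–Martin oxidation of both secondary alcohols in one operation under buffered conditions, which restores the ring ketone, removes the two carbinol stereocentres and should spare the epoxide and keep the skipped enone from drifting into conjugation.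

Step 10
Reactants: 18 (1S,3S,4S,6S)-1-methyl-4-(6-methyl-3-oxohepta-1,5-dien-2-yl)-2-oxo-7-oxabicyclo[4.1.0]heptan-3-yl (2E)-2-methylbut-2-enoate
Product: 19 (1S,3S,4S,6S)-4-[(4E)-6-hydroperoxy-6-methyl-3-oxohepta-1,4-dien-2-yl]-1-methyl-2-oxo-7-oxabicyclo[4.1.0]heptan-3-yl (2E)-2-methylbut-2-enoate (target)
Conditions: O2, tetraphenylporphyrin (cat.), white LED, CH2Cl2, −20 °C
Reagents that add atoms: dioxygen, O=O
Why: Schenck ene reaction of singlet oxygen with the only electron-rich alkene, in which oxygen bonds to the dimethyl-substituted carbon while a hydrogen of the CH2 next to the carbonyl is transferred, so that the alkene moves into conjugation as the E-enone (the course known for β,γ-unsaturated ketones) and the methylene-enone and tiglate alkenes should stay inert.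

**Compound list**

1 | 2-bromoprop-2-en-1-ol | OCC(Br)=C | starting material
2 | (triphenylphosphoranylidene)acetaldehyde | O=CC=P(c1ccccc1)(c1ccccc1)c1ccccc1 | starting material
3 | 2-bromoprop-2-enal | O=CC(Br)=C | intermediate
4 | (2E)-4-bromopenta-2,4-dienal | O=C/C=C/C(Br)=C | intermediate
5 | tert-butyl 3-oxopentanoate | CCC(=O)CC(=O)OC(C)(C)C | starting material
6 | tert-butyl 2-bromo-3-oxopentanoate (racemic) | CCC(=O)C(Br)C(=O)OC(C)(C)C | intermediate
7 | tiglic acid, (2E)-2-methylbut-2-enoic acid | C/C=C(\C)C(=O)O | starting material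
8 | tert-butyl 2-{[(2E)-2-methylbut-2-enoyl]oxy}-3-oxopentanoate (racemic) | CCC(=O)C(OC(=O)/C(C)=C/C)C(=O)OC(C)(C)C | intermediate
9 | tert-butyl 2-[(3R)-2-bromo-5-oxopent-1-en-3-yl]-2-{[(2E)-2-methylbut-2-enoyl]oxy}-3-oxopentanoate (both epimers at C2) | C=C(Br)[C@H](CC=O)C(OC(=O)/C(C)=C/C)(C(=O)OC(C)(C)C)C(=O)CC | intermediate
10 | tert-butyl (6R)-6-(1-bromoethenyl)-3-methyl-1-{[(2E)-2-methylbut-2-enoyl]oxy}-2-oxocyclohex-3-ene-1-carboxylate (both epimers at C1) | C=C(Br)[C@@H]1CC=C(C)C(=O)C1(OC(=O)/C(C)=C/C)C(=O)OC(C)(C)C | intermediate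
11 | (6R)-6-(1-bromoethenyl)-3-methyl-1-{[(2E)-2-methylbut-2-enoyl]oxy}-2-oxocyclohex-3-ene-1-carboxylic acid (both epimers at C1) | C=C(Br)[C@@H]1CC=C(C)C(=O)C1(OC(=O)/C(C)=C/C)C(=O)O | intermediate
12 | (1S,6R)-6-(1-bromoethenyl)-3-methyl-2-oxocyclohex-3-en-1-yl (2E)-2-methylbut-2-enoate (ester and bromoethenyl trans) | C=C(Br)[C@@H]1CC=C(C)C(=O)[C@H]1OC(=O)/C(C)=C/C | intermediate
13 | (1S,2S,6R)-6-(1-bromoethenyl)-2-hydroxy-3-methylcyclohex-3-en-1-yl (2E)-2-methylbut-2-enoate (hydroxyl cis to bromoethenyl, trans to ester) | C=C(Br)[C@@H]1CC=C(C)[C@H](O)[C@H]1OC(=O)/C(C)=C/C | intermediate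
14 | (1R,2R,3S,4R,6S)-4-(1-bromoethenyl)-2-hydroxy-1-methyl-7-oxabicyclo[4.1.0]heptan-3-yl (2E)-2-methylbut-2-enoate (epoxide cis to hydroxyl and bromoethenyl) | C=C(Br)[C@@H]1C[C@@H]2O[C@]2(C)[C@H](O)[C@H]1OC(=O)/C(C)=C/C | intermediate
15 | 4-methylpent-3-en-1-ol | CC(C)=CCCO | starting material
16 | 4-methylpent-3-enal | CC(C)=CCC=O | intermediate
17 | (1R,2R,3S,4S,6S)-2-hydroxy-4-(3-hydroxy-6-methylhepta-1,5-dien-2-yl)-1-methyl-7-oxabicyclo[4.1.0]heptan-3-yl (2E)-2-methylbut-2-enoate (both epimers at the side-chain carbinol) | C=C(C(O)CC=C(C)C)[C@@H]1C[C@@H]2O[C@]2(C)[C@H](O)[C@H]1OC(=O)/C(C)=C/C | intermediate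
18 | (1S,3S,4S,6S)-1-methyl-4-(6-methyl-3-oxohepta-1,5-dien-2-yl)-2-oxo-7-oxabicyclo[4.1.0]heptan-3-yl (2E)-2-methylbut-2-enoate | C=C(C(=O)CC=C(C)C)[C@@H]1C[C@@H]2O[C@]2(C)C(=O)[C@H]1OC(=O)/C(C)=C/C | intermediate
19 | (1S,3S,4S,6S)-4-[(4E)-6-hydroperoxy-6-methyl-3-oxohepta-1,4-dien-2-yl]-1-methyl-2-oxo-7-oxabicyclo[4.1.0]heptan-3-yl (2E)-2-methylbut-2-enoate | C=C(C(=O)/C=C/C(C)(C)OO)[C@@H]1C[C@@H]2O[C@]2(C)C(=O)[C@H]1OC(=O)/C(C)=C/C | target

**Totals**

Total step count: 10. Longest linear sequence: 8 steps (steps 2, 3, 4, 5, 6, 8, 9, 10).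

**Steps most likely to fail**

1. Step 4 (proposed new method). The fully substituted donor may add slowly, attack may drift to the diene terminus (1,6-addition), equilibration at the acyloxy-bearing carbon may stop at a mixture of epimers, or tiglic acid may be lost with aromatisation in the hot acid stage. Fallback by known chemistry, setting out from 4 and 5 and returning at 12: under the same amine catalyst the unsubstituted keto ester 5 adds to 4 to give the Michael adduct tert-butyl 2-[(3R)-2-bromo-5-oxopent-1-en-3-yl]-3-oxopentanoate F1. TsOH in warm toluene then closes the ring to the cyclohexenone tert-butyl ester F2, cleaves it to the keto acid F3 and, after loss of CO2, leaves (5R)-5-(1-bromoethenyl)-2-methylcyclohex-2-en-1-one F4. Its kinetic cross-conjugated lithium enolate (LiN(SiMe3)2, THF, −78 °C) is hydroxylated with 2-(phenylsulfonyl)-3-phenyloxaziridine on the face away from the bromoethenyl group to give the trans-hydroxy enone (5R,6S)-5-(1-bromoethenyl)-6-hydroxy-2-methylcyclohex-2-en-1-one F5. Steglich esterification of F5 with 7 (DCC, DMAP, CH2Cl2) gives 12; here the oxygen-bearing centre is set under kinetic instead of thermodynamic control.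

2. Step 10. Hydrogen abstraction may take place from a methyl group instead of the methylene next to the carbonyl, which leads to the secondary allylic hydroperoxide, and the product may be lost by radical decomposition. Fallback, setting out from 14 and returning at 19, in which the hydroperoxide arrives ready-made and masked and the E-alkene is built by olefination:
   - 14 is coupled under the conditions of step 8 with diethyl (2-oxoethyl)phosphonate to give the hydroxy phosphonate F6, and Dess–Martin oxidation as in step 9 gives the keto phosphonate F7.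
   - Separately, 2-methylbut-3-en-2-ol is converted with 50 % H2O2 and catalytic H2SO4 into 2-methylbut-3-en-2-yl hydroperoxide F8, which is masked with 2-methoxypropene (PPTS) as the peroxyketal 3-[(2-methoxypropan-2-yl)peroxy]-3-methylbut-1-ene F9 and ozonised (O3, CH2Cl2, −78 °C; PPh3) to the peroxy aldehyde 2-[(2-methoxypropan-2-yl)peroxy]-2-methylpropanal F10.
   - Horner–Wadsworth–Emmons olefination of F10 with F7 (Ba(OH)2, wet THF) gives the masked hydroperoxy E-enone F11, and AcOH/THF/H2O at rt releases 19.

3. Step 8. Nickel may insert slowly into the hindered 1,1-disubstituted bromoalkene, the alkenylchromium species may be protonated by the free hydroxyl group, or the β,γ-unsaturated aldehyde may drift into conjugation before it is consumed. Fallback, setting out from 14 and returning at 17, in which the side-chain carbon becomes the electrophile: formylation of the bromoalkene (Pd(PPh3)4, CO, Bu3SnH, THF, 50 °C) gives the 2-substituted acrolein F12. Barbier allylation in water-containing solvent (allyl bromide, In powder, THF/H2O) gives the homoallylic alcohol F13. Cross-metathesis with 2-methylbut-2-ene (second-generation Grubbs catalyst, CH2Cl2, 40 °C) turns the terminal alkene into the prenyl group and gives 17.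

**Further compounds**

F1 | step 4 | tert-butyl 2-[(3R)-2-bromo-5-oxopent-1-en-3-yl]-3-oxopentanoate | C=C(Br)[C@H](CC=O)C(C(=O)OC(C)(C)C)C(=O)CC
F2 | step 4 | tert-butyl (6R)-6-(1-bromoethenyl)-3-methyl-2-oxocyclohex-3-ene-1-carboxylate | C=C(Br)[C@@H]1CC=C(C)C(=O)C1C(=O)OC(C)(C)C
F3 | step 4 | (6R)-6-(1-bromoethenyl)-3-methyl-2-oxocyclohex-3-ene-1-carboxylic acid | C=C(Br)[C@@H]1CC=C(C)C(=O)C1C(=O)O
F4 | step 4 | (5R)-5-(1-bromoethenyl)-2-methylcyclohex-2-en-1-one | C=C(Br)[C@@H]1CC=C(C)C(=O)C1
F5 | step 4 | (5R,6S)-5-(1-bromoethenyl)-6-hydroxy-2-methylcyclohex-2-en-1-one | C=C(Br)[C@@H]1CC=C(C)C(=O)[C@H]1O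
F6 | step 10 | (1R,2R,3S,4S,6S)-4-[4-(diethoxyphosphoryl)-3-hydroxybut-1-en-2-yl]-2-hydroxy-1-methyl-7-oxabicyclo[4.1.0]heptan-3-yl (2E)-2-methylbut-2-enoate | C=C(C(O)CP(=O)(OCC)OCC)[C@@H]1C[C@@H]2O[C@]2(C)[C@H](O)[C@H]1OC(=O)/C(C)=C/C
F7 | step 10 | (1S,3S,4S,6S)-4-[4-(diethoxyphosphoryl)-3-oxobut-1-en-2-yl]-1-methyl-2-oxo-7-oxabicyclo[4.1.0]heptan-3-yl (2E)-2-methylbut-2-enoate | C=C(C(=O)CP(=O)(OCC)OCC)[C@@H]1C[C@@H]2O[C@]2(C)C(=O)[C@H]1OC(=O)/C(C)=C/C
F8 | step 10 | 2-methylbut-3-en-2-yl hydroperoxide | C=CC(C)(C)OO
F9 | step 10 | 3-[(2-methoxypropan-2-yl)peroxy]-3-methylbut-1-ene | C=CC(C)(C)OOC(C)(C)OC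
F10 | step 10 | 2-[(2-methoxypropan-2-yl)peroxy]-2-methylpropanal | O=CC(C)(C)OOC(C)(C)OC
F11 | step 10 | (1S,3S,4S,6S)-4-{(4E)-6-[(2-methoxypropan-2-yl)peroxy]-6-methyl-3-oxohepta-1,4-dien-2-yl}-1-methyl-2-oxo-7-oxabicyclo[4.1.0]heptan-3-yl (2E)-2-methylbut-2-enoate | C=C(C(=O)/C=C/C(C)(C)OOC(C)(C)OC)[C@@H]1C[C@@H]2O[C@]2(C)C(=O)[C@H]1OC(=O)/C(C)=C/C
F12 | step 8 | (1R,2R,3S,4S,6S)-2-hydroxy-1-methyl-4-(3-oxoprop-1-en-2-yl)-7-oxabicyclo[4.1.0]heptan-3-yl (2E)-2-methylbut-2-enoate | C=C(C=O)[C@@H]1C[C@@H]2O[C@]2(C)[C@H](O)[C@H]1OC(=O)/C(C)=C/C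
F13 | step 8 | (1R,2R,3S,4S,6S)-2-hydroxy-4-(3-hydroxyhexa-1,5-dien-2-yl)-1-methyl-7-oxabicyclo[4.1.0]heptan-3-yl (2E)-2-methylbut-2-enoate (both epimers at the side-chain carbinol) | C=C(C(O)CC=C)[C@@H]1C[C@@H]2O[C@]2(C)[C@H](O)[C@H]1OC(=O)/C(C)=C/C
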